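**Retrosynthetic overview**
1. Target ⇐ TBS ether 19 ⇐ ketone 17: equatorial MeMgBr addition sets the axial C7' carbinol of the right half (the half with the free secondary OH), and the three alkoxides are acetylated in the same flask.
2. Central CH2–CH2 bond ⇐ Giese addition of the left-half primary iodide 13 to the right-half exocyclic enone 16.
3. 13 and 16 ⇐ one bicyclic β-keto ester 9. Left: methylenation, α-face epoxidation, LiAlH4 (equatorial tertiary OH). Right: silyl enol ether, DIBAL-H, acid (α-methylene ketone).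
4. 9 ⇐ acyclic diepoxy β-keto ester 6 by one epoxonium cascade: the oxepane ring closes first, the cyclohexanone ring second (trans-fused).
5. 6 ⇐ geraniol (double Shi epoxidation) + methyl acetoacetate (dianion alkylation).

Assumption: the L-fructose-derived enantiomer of the Shi ketone (made from L-sorbose) is taken as a purchasable catalyst; ring locants follow 1-benzoxepine numbering (O1, C2–C5, C5a, C6–C9, C9a).

**Route**

Step 1
Reactants: 1 geraniol
Product: 2 (2S,3S,6S)-2,3:6,7-diepoxy-3,7-dimethyloctan-1-ol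
Conditions: L-fructose-derived Shi ketone (0.6 equiv), KHSO5 (as 2KHSO5·KHSO4·K2SO4), K2CO3, Bu4NHSO4, MeCN/DMM–aq. Na2B4O7 buffer (pH 10.5), 0 °C
Reagents that add atoms: potassium peroxymonosulfate [K+].[O-]S(=O)(=O)OO
Why: Shi asymmetric epoxidation, in which the dioxirane of the L-fructose-derived ketone epoxidises both trisubstituted alkenes through the spiro transition state with the same facial sense, setting 2S,3S and 6S (the D-fructose ketone gives the all-R series).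

Step 2
Reactants: 2 (2S,3S,6S)-2,3:6,7-diepoxy-3,7-dimethyloctan-1-ol; 3 methyl acetoacetate
Product: 6 methyl (6S,7S,10S)-6,7:10,11-diepoxy-7,11-dimethyl-3-oxododecanoate, via epoxy triflate 4 (not isolated), via acetoacetate dianion 5 (not isolated)
Conditions: 2, Tf2O, 2,6-lutidine, CH2Cl2, −78 °C; cannulate into 5 (from 3, NaH then n-BuLi, THF, 0 °C) at −78 °C; AcOH quench at −78 °C
Reagents that add atoms: none
Why: Weiler dianion alkylation, in which the γ-carbanion displaces the primary triflate by SN2 at −78 °C faster than it opens either trisubstituted epoxide, so the three epoxide stereocentres pass through unchanged.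

Step 3
Reactants: 6 methyl (6S,7S,10S)-6,7:10,11-diepoxy-7,11-dimethyl-3-oxododecanoate
Product: 9 methyl (3S,5aS,6S,9aS)-3-hydroxy-2,2,5a-trimethyl-7-oxodecahydro-1-benzoxepine-6-carboxylate, via TMS enol ether 7 (not isolated), via TMS ether 8 (not isolated)
Conditions: BSA, CH2Cl2, rt, evaporate; Me3SiOTf (0.3 equiv), 2,6-di-tert-butyl-4-methylpyridine (0.5 equiv), CH2Cl2, −78 °C; aq. citric acid/THF work-up
Reagents that add atoms: none
Why: Tandem epoxide-opening oxa-/carbacyclisation (epoxonium cascade with Mukaiyama-type enol silane termination), in which silylation of the terminal epoxide triggers attack of the internal epoxide oxygen at the tertiary carbon (oxepane; C3 and C9a keep their epoxide configurations) and the enol silane carbon then opens the bicyclic epoxonium at its tertiary carbon with inversion through a chair (trans ring fusion at C5a), the enolisable C6 settling with the ester equatorial.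

Step 4
Reactants: 9 methyl (3S,5aS,6S,9aS)-3-hydroxy-2,2,5a-trimethyl-7-oxodecahydro-1-benzoxepine-6-carboxylate
Product: 10 methyl (3S,5aS,6R,9aS)-3-hydroxy-2,2,5a-trimethyl-7-methylidenedecahydro-1-benzoxepine-6-carboxylate
Conditions: Ph3PCH3Br (4 equiv), KN(SiMe3)2, toluene/THF, 0 → 60 °C
Reagents that add atoms: methyltriphenylphosphonium bromide C[P+](c1ccccc1)(c1ccccc1)c1ccccc1.[Br-]
Why: Wittig methylenation, in which the ylide adds to the hindered ketone because enolisation towards C6 is disfavoured by A(1,3) strain between the ester and the neighbouring quaternary carbon, and C6 keeps its equatorial ester.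

Step 5
Reactants: 10 methyl (3S,5aS,6R,9aS)-3-hydroxy-2,2,5a-trimethyl-7-methylidenedecahydro-1-benzoxepine-6-carboxylate
Product: 11 methyl (3S,5aS,6S,7S,9aS)-3-hydroxy-2,2,5a-trimethyloctahydro-2H-spiro[1-benzoxepine-7,2'-oxirane]-6-carboxylate
Conditions: mCPBA, NaHCO3, CH2Cl2, 0 °C
Reagents that add atoms: 3-chloroperoxybenzoic acid OOC(=O)c1cccc(Cl)c1
Why: Prilezhaev epoxidation, in which the peracid attacks the exocyclic alkene from the α face, opposite the 1,3-related axial C5a methyl, so that at C7 the epoxide oxygen is equatorial (α) and the CH2 axial (β).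

Step 6
Reactants: 11 methyl (3S,5aS,6S,7S,9aS)-3-hydroxy-2,2,5a-trimethyloctahydro-2H-spiro[1-benzoxepine-7,2'-oxirane]-6-carboxylate
Product: 12 (3S,5aS,6R,7S,9aS)-6-(hydroxymethyl)-2,2,5a,7-tetramethyldecahydro-1-benzoxepine-3,7-diol
Conditions: LiAlH4, THF, 0 °C → reflux; Fieser work-up
Reagents that add atoms: none
Why: Hydride reduction, in which LiAlH4 reduces the ester to the primary alcohol and opens the spiro-epoxide by SN2 attack at its CH2, turning that carbon into the axial 7-methyl and leaving the equatorial C7–O bond from step 5 untouched.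

Step 7
Reactants: 12 (3S,5aS,6R,7S,9aS)-6-(hydroxymethyl)-2,2,5a,7-tetramethyldecahydro-1-benzoxepine-3,7-diol
Product: 13 (3S,5aS,6S,7S,9aS)-6-(iodomethyl)-2,2,5a,7-tetramethyldecahydro-1-benzoxepine-3,7-diol
Conditions: I2, PPh3, imidazole, THF/MeCN, 0 °C → 40 °C
Reagents that add atoms: iodine II
Why: Appel-type (Garegg–Samuelsson) iodination, in which the alkoxyphosphonium forms only at the primary hydroxyl and is displaced by iodide while the hindered secondary and the tertiary hydroxyls do not react.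

Step 8
Reactants: 9 methyl (3S,5aS,6S,9aS)-3-hydroxy-2,2,5a-trimethyl-7-oxodecahydro-1-benzoxepine-6-carboxylate
Product: 14 methyl (3S,5aS,9aS)-3,7-bis{[tert-butyl(dimethyl)silyl]oxy}-2,2,5a-trimethyl-2,3,4,5,5a,8,9,9a-octahydro-1-benzoxepine-6-carboxylate
Conditions: NaH (2.2 equiv), THF, 0 °C; t-BuMe2SiOTf (2.4 equiv), −78 → 0 °C
Reagents that add atoms: tert-butyldimethylsilyl triflate CC(C)(C)[Si](C)(C)OS(=O)(=O)C(F)(F)F
Why: O-silylation of the sodium alkoxide and of the β-keto ester enolate, in which the hard silyl triflate reacts at oxygen of both, protecting the 3-hydroxyl and fixing the ketone as its conjugated silyl enol ether regiospecifically towards C6.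

Step 9
Reactants: 14 methyl (3S,5aS,9aS)-3,7-bis{[tert-butyl(dimethyl)silyl]oxy}-2,2,5a-trimethyl-2,3,4,5,5a,8,9,9a-octahydro-1-benzoxepine-6-carboxylate
Product: 16 (3S,5aS,9aS)-3-{[tert-butyl(dimethyl)silyl]oxy}-2,2,5a-trimethyl-6-methylideneoctahydro-1-benzoxepin-7(2H)-one, via allylic alcohol 15 (not isolated)
Conditions: i-Bu2AlH, toluene, −78 → 0 °C, aqueous work-up; then oxalic acid (cat.), wet THF, rt
Reagents that add atoms: none
Why: DIBAL-H 1,2-reduction of the β-silyloxy enoate to the allylic alcohol followed by acid-catalysed allylic ionisation and desilylation (Stork–Danheiser-type transposition), which expels water and the enol silyl group to leave the α-methylene ketone while the secondary silyl ether survives.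

Step 10
Reactants: 13 (3S,5aS,6S,7S,9aS)-6-(iodomethyl)-2,2,5a,7-tetramethyldecahydro-1-benzoxepine-3,7-diol; 16 (3S,5aS,9aS)-3-{[tert-butyl(dimethyl)silyl]oxy}-2,2,5a-trimethyl-6-methylideneoctahydro-1-benzoxepin-7(2H)-one
Product: 17 (3S,5aS,6S,9aS)-3-{[tert-butyl(dimethyl)silyl]oxy}-6-{2-[(3S,5aS,6S,7S,9aS)-3,7-dihydroxy-2,2,5a,7-tetramethyldecahydro-1-benzoxepin-6-yl]ethyl}-2,2,5a-trimethyloctahydro-1-benzoxepin-7(2H)-one
Conditions: 16 (1.5 equiv), (Me3Si)3SiH (syringe pump), AIBN (cat.), toluene, 80 °C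
Reagents that add atoms: none
Why: Giese radical conjugate addition, in which the primary radical from the C–I bond adds to the unhindered CH2 terminus of the exocyclic enone and the α-keto radical takes hydrogen from the silane on the face opposite the angular methyl, giving the equatorial (6S) side chain, which is also the thermodynamic epimer.

Step 11
Reactants: 17 (3S,5aS,6S,9aS)-3-{[tert-butyl(dimethyl)silyl]oxy}-6-{2-[(3S,5aS,6S,7S,9aS)-3,7-dihydroxy-2,2,5a,7-tetramethyldecahydro-1-benzoxepin-6-yl]ethyl}-2,2,5a-trimethyloctahydro-1-benzoxepin-7(2H)-one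
Product: 19 (3S,5aS,6S,7S,9aS)-6-{2-[(3S,5aS,6S,7R,9aS)-7-(acetyloxy)-3-{[tert-butyl(dimethyl)silyl]oxy}-2,2,5a,7-tetramethyldecahydro-1-benzoxepin-6-yl]ethyl}-2,2,5a,7-tetramethyldecahydro-1-benzoxepine-3,7-diyl diacetate, via bromomagnesium trialkoxide 18 (not isolated)
Conditions: MeMgBr (4 equiv), THF, −78 → 0 °C; then Ac2O (10 equiv), DMAP (cat.), 0 → 40 °C
Reagents that add atoms: methylmagnesium bromide C[Mg]Br; acetic anhydride CC(=O)OC(C)=O
Why: Grignard 1,2-addition with O-acylation of the alkoxides in the same flask, in which MeMgBr attacks the ketone along the equatorial trajectory because the axial path is blocked by the 1,3-diaxial C5a' methyl (methyl equatorial, oxygen axial, 7'R) and the three bromomagnesium alkoxides are then trapped by Ac2O/DMAP.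

Step 12
Reactants: 19 (3S,5aS,6S,7S,9aS)-6-{2-[(3S,5aS,6S,7R,9aS)-7-(acetyloxy)-3-{[tert-butyl(dimethyl)silyl]oxy}-2,2,5a,7-tetramethyldecahydro-1-benzoxepin-6-yl]ethyl}-2,2,5a,7-tetramethyldecahydro-1-benzoxepine-3,7-diyl diacetate
Product: 20 (3S,5aS,6S,7S,9aS)-6-{2-[(3S,5aS,6S,7R,9aS)-7-(acetyloxy)-3-hydroxy-2,2,5a,7-tetramethyldecahydro-1-benzoxepin-6-yl]ethyl}-2,2,5a,7-tetramethyldecahydro-1-benzoxepine-3,7-diyl diacetate (CNP0169816.2)
Conditions: HF·pyridine, THF/pyridine, 0 °C → rt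
Reagents that add atoms: none
Why: Fluoride-mediated desilylation, in which HF·pyridine cleaves the Si–O bond of the secondary silyl ether while the secondary and the two tertiary acetates are inert to the buffered fluoride.

**Compound list**

1 | geraniol, (2E)-3,7-dimethylocta-2,6-dien-1-ol | CC(C)=CCC/C(C)=C/CO | starting material
2 | (2S,3S,6S)-2,3:6,7-diepoxy-3,7-dimethyloctan-1-ol | OC[C@@H]1O[C@@]1(C)CC[C@@H]1OC1(C)C | intermediate
3 | methyl acetoacetate (methyl 3-oxobutanoate) | COC(=O)CC(C)=O | starting material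
4 | [(2S,3S)-3-{2-[(2S)-3,3-dimethyloxiran-2-yl]ethyl}-3-methyloxiran-2-yl]methyl trifluoromethanesulfonate (not isolated) | FC(F)(F)S(=O)(=O)OC[C@@H]1O[C@@]1(C)CC[C@@H]1OC1(C)C | intermediate
5 | sodium lithium dianion of methyl acetoacetate (not isolated) | [Na+].[Li+].COC(=O)[CH-]C(=O)[CH2-] | intermediate
6 | methyl (6S,7S,10S)-6,7:10,11-diepoxy-7,11-dimethyl-3-oxododecanoate | COC(=O)CC(=O)CC[C@@H]1O[C@@]1(C)CC[C@@H]1OC1(C)C | intermediate
7 | methyl (2Z,6S,7S,10S)-6,7:10,11-diepoxy-7,11-dimethyl-3-[(trimethylsilyl)oxy]dodec-2-enoate (not isolated; enol ether geometry is inconsequential) | COC(=O)/C=C(\O[Si](C)(C)C)CC[C@@H]1O[C@@]1(C)CC[C@@H]1OC1(C)C | intermediate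
8 | methyl (3S,5aS,6S,9aS)-2,2,5a-trimethyl-7-oxo-3-[(trimethylsilyl)oxy]decahydro-1-benzoxepine-6-carboxylate (not isolated) | C[Si](C)(C)O[C@H]1CC[C@]2(C)[C@H](CCC(=O)[C@H]2C(=O)OC)OC1(C)C | intermediate
9 | methyl (3S,5aS,6S,9aS)-3-hydroxy-2,2,5a-trimethyl-7-oxodecahydro-1-benzoxepine-6-carboxylate (trans-fused, ester equatorial) | O[C@H]1CC[C@]2(C)[C@H](CCC(=O)[C@H]2C(=O)OC)OC1(C)C | intermediate
10 | methyl (3S,5aS,6R,9aS)-3-hydroxy-2,2,5a-trimethyl-7-methylidenedecahydro-1-benzoxepine-6-carboxylate | O[C@H]1CC[C@]2(C)[C@H](CCC(=C)[C@H]2C(=O)OC)OC1(C)C | intermediate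
11 | methyl (3S,5aS,6S,7S,9aS)-3-hydroxy-2,2,5a-trimethyloctahydro-2H-spiro[1-benzoxepine-7,2'-oxirane]-6-carboxylate (epoxide O equatorial/α, CH2 axial/β) | O[C@H]1CC[C@]2(C)[C@H](CC[C@@]3(CO3)[C@H]2C(=O)OC)OC1(C)C | intermediate
12 | (3S,5aS,6R,7S,9aS)-6-(hydroxymethyl)-2,2,5a,7-tetramethyldecahydro-1-benzoxepine-3,7-diol | O[C@H]1CC[C@]2(C)[C@H](CC[C@](C)(O)[C@H]2CO)OC1(C)C | intermediate
13 | (3S,5aS,6S,7S,9aS)-6-(iodomethyl)-2,2,5a,7-tetramethyldecahydro-1-benzoxepine-3,7-diol | O[C@H]1CC[C@]2(C)[C@H](CC[C@](C)(O)[C@H]2CI)OC1(C)C | intermediate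
14 | methyl (3S,5aS,9aS)-3,7-bis{[tert-butyl(dimethyl)silyl]oxy}-2,2,5a-trimethyl-2,3,4,5,5a,8,9,9a-octahydro-1-benzoxepine-6-carboxylate | CC(C)(C)[Si](C)(C)O[C@H]1CC[C@]2(C)[C@H](CCC(O[Si](C)(C)C(C)(C)C)=C2C(=O)OC)OC1(C)C | intermediate
15 | [(3S,5aS,9aS)-3,7-bis{[tert-butyl(dimethyl)silyl]oxy}-2,2,5a-trimethyl-2,3,4,5,5a,8,9,9a-octahydro-1-benzoxepin-6-yl]methanol (not isolated) | CC(C)(C)[Si](C)(C)O[C@H]1CC[C@]2(C)[C@H](CCC(O[Si](C)(C)C(C)(C)C)=C2CO)OC1(C)C | intermediate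
16 | (3S,5aS,9aS)-3-{[tert-butyl(dimethyl)silyl]oxy}-2,2,5a-trimethyl-6-methylideneoctahydro-1-benzoxepin-7(2H)-one | CC(C)(C)[Si](C)(C)O[C@H]1CC[C@]2(C)[C@H](CCC(=O)C2=C)OC1(C)C | intermediate
17 | (3S,5aS,6S,9aS)-3-{[tert-butyl(dimethyl)silyl]oxy}-6-{2-[(3S,5aS,6S,7S,9aS)-3,7-dihydroxy-2,2,5a,7-tetramethyldecahydro-1-benzoxepin-6-yl]ethyl}-2,2,5a-trimethyloctahydro-1-benzoxepin-7(2H)-one | O[C@H]1CC[C@]2(C)[C@H](CC[C@](C)(O)[C@H]2CC[C@H]2[C@]3(C)CC[C@H](O[Si](C)(C)C(C)(C)C)C(C)(C)O[C@H]3CCC2=O)OC1(C)C | intermediate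
18 | tris(bromomagnesium) alkoxide of (3S,5aS,6S,7S,9aS)-6-{2-[(3S,5aS,6S,7R,9aS)-3-{[tert-butyl(dimethyl)silyl]oxy}-7-hydroxy-2,2,5a,7-tetramethyldecahydro-1-benzoxepin-6-yl]ethyl}-2,2,5a,7-tetramethyldecahydro-1-benzoxepine-3,7-diol (not isolated) | Br[Mg]O[C@H]1CC[C@]2(C)[C@H](CC[C@](C)(O[Mg]Br)[C@H]2CC[C@H]2[C@]3(C)CC[C@H](O[Si](C)(C)C(C)(C)C)C(C)(C)O[C@H]3CC[C@@]2(C)O[Mg]Br)OC1(C)C | intermediate
19 | (3S,5aS,6S,7S,9aS)-6-{2-[(3S,5aS,6S,7R,9aS)-7-(acetyloxy)-3-{[tert-butyl(dimethyl)silyl]oxy}-2,2,5a,7-tetramethyldecahydro-1-benzoxepin-6-yl]ethyl}-2,2,5a,7-tetramethyldecahydro-1-benzoxepine-3,7-diyl diacetate | CC(=O)O[C@H]1CC[C@]2(C)[C@H](CC[C@](C)(OC(C)=O)[C@H]2CC[C@H]2[C@]3(C)CC[C@H](O[Si](C)(C)C(C)(C)C)C(C)(C)O[C@H]3CC[C@@]2(C)OC(C)=O)OC1(C)C | intermediate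
20 | (3S,5aS,6S,7S,9aS)-6-{2-[(3S,5aS,6S,7R,9aS)-7-(acetyloxy)-3-hydroxy-2,2,5a,7-tetramethyldecahydro-1-benzoxepin-6-yl]ethyl}-2,2,5a,7-tetramethyldecahydro-1-benzoxepine-3,7-diyl diacetate | CC(=O)O[C@H]1CC[C@]2(C)[C@H](CC[C@](C)(OC(C)=O)[C@H]2CC[C@H]2[C@]3(C)CC[C@H](O)C(C)(C)O[C@H]3CC[C@@]2(C)OC(C)=O)OC1(C)C | target

**Step count and risk**

Total steps: 12. Longest linear sequence: 10 steps (steps 1–7, then 10–12, from geraniol); the right-half branch is steps 1–3, 8 and 9.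

Steps most likely to fail:

Step 3 (the epoxonium cascade with a β-keto ester enol silane as terminator has no direct precedent; steps 4 and 8 depend on it). The fallback sets out from 6 and changes the terminating nucleophile to an allylsilane, which also delivers the methylidene group of step 4. NaH and ClP(O)(OEt)2 in Et2O at 0 °C give methyl (2Z,6S,7S,10S)-3-[(diethoxyphosphoryl)oxy]-6,7:10,11-diepoxy-7,11-dimethyldodec-2-enoate F1. Coupling with Me3SiCH2MgCl under Ni(acac)2 catalysis gives methyl (2Z,6S,7S,10S)-6,7:10,11-diepoxy-7,11-dimethyl-3-[(trimethylsilyl)methyl]dodec-2-enoate F2. Me3SiOTf and 2,6-di-tert-butyl-4-methylpyridine at −78 °C then run the same cascade with SE2' termination to methyl (3S,5aS,6R,9aS)-2,2,5a-trimethyl-7-methylidene-3-[(trimethylsilyl)oxy]decahydro-1-benzoxepine-6-carboxylate F3, which is hydrolysed on work-up; the route is rejoined at 10. The 9 needed for step 8 is then taken from 10 by ozonolysis (O3, then Me2S).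

Step 10 (a radical fragment coupling of two advanced partners near 1:1, with premature reduction of the iodide or of the enone as competitors). The fallback sets out from 13 and replaces the radical by a sulfone-stabilised carbanion. PhSO2Na in DMF at 80 °C gives (3S,5aS,6S,7S,9aS)-6-[(benzenesulfonyl)methyl]-2,2,5a,7-tetramethyldecahydro-1-benzoxepine-3,7-diol F4. Its trilithio derivative (LiN(i-Pr)2, THF/DMPU, −78 °C) adds 1,4 to enone 16 to give (3S,5aS,6S,9aS)-6-{2-(benzenesulfonyl)-2-[(3S,5aS,6S,7S,9aS)-3,7-dihydroxy-2,2,5a,7-tetramethyldecahydro-1-benzoxepin-6-yl]ethyl}-3-{[tert-butyl(dimethyl)silyl]oxy}-2,2,5a-trimethyloctahydro-1-benzoxepin-7(2H)-one F5 (both epimers at the sulfonyl carbon). Reductive desulfonylation with Na/Hg and Na2HPO4 in MeOH at −20 °C rejoins the route at 17.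

Step 11 (three alkoxides, one of them a very hindered axial tertiary one, must all be acetylated in the flask). The fallback sets out from 13 and spreads the acetylations over the route. Ac2O, DMAP and Et3N at 60 °C give (3S,5aS,6S,7S,9aS)-6-(iodomethyl)-2,2,5a,7-tetramethyldecahydro-1-benzoxepine-3,7-diyl diacetate F6. The Giese coupling with 16 under the conditions of step 10 gives (3S,5aS,6S,7S,9aS)-6-{2-[(3S,5aS,6S,9aS)-3-{[tert-butyl(dimethyl)silyl]oxy}-2,2,5a-trimethyl-7-oxodecahydro-1-benzoxepin-6-yl]ethyl}-2,2,5a,7-tetramethyldecahydro-1-benzoxepine-3,7-diyl diacetate F7. MeCeCl2 (from MeLi and CeCl3, THF, −78 °C) adds to the ketone only, giving (3S,5aS,6S,7S,9aS)-6-{2-[(3S,5aS,6S,7R,9aS)-3-{[tert-butyl(dimethyl)silyl]oxy}-7-hydroxy-2,2,5a,7-tetramethyldecahydro-1-benzoxepin-6-yl]ethyl}-2,2,5a,7-tetramethyldecahydro-1-benzoxepine-3,7-diyl diacetate F8. This single tertiary alcohol is acetylated on its own (Ac2O, DMAP, Et3N, 60 °C), rejoining the route at 19.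

**Further compounds**

F1 | step 3 | methyl (2Z,6S,7S,10S)-3-[(diethoxyphosphoryl)oxy]-6,7:10,11-diepoxy-7,11-dimethyldodec-2-enoate | COC(=O)/C=C(\OP(=O)(OCC)OCC)CC[C@@H]1O[C@@]1(C)CC[C@@H]1OC1(C)C
F2 | step 3 | methyl (2Z,6S,7S,10S)-6,7:10,11-diepoxy-7,11-dimethyl-3-[(trimethylsilyl)methyl]dodec-2-enoate | COC(=O)/C=C(\C[Si](C)(C)C)CC[C@@H]1O[C@@]1(C)CC[C@@H]1OC1(C)C
F3 | step 3 | methyl (3S,5aS,6R,9aS)-2,2,5a-trimethyl-7-methylidene-3-[(trimethylsilyl)oxy]decahydro-1-benzoxepine-6-carboxylate | C[Si](C)(C)O[C@H]1CC[C@]2(C)[C@H](CCC(=C)[C@H]2C(=O)OC)OC1(C)C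
F4 | step 10 | (3S,5aS,6S,7S,9aS)-6-[(benzenesulfonyl)methyl]-2,2,5a,7-tetramethyldecahydro-1-benzoxepine-3,7-diol | O[C@H]1CC[C@]2(C)[C@H](CC[C@](C)(O)[C@H]2CS(=O)(=O)c2ccccc2)OC1(C)C
F5 | step 10 | (3S,5aS,6S,9aS)-6-{2-(benzenesulfonyl)-2-[(3S,5aS,6S,7S,9aS)-3,7-dihydroxy-2,2,5a,7-tetramethyldecahydro-1-benzoxepin-6-yl]ethyl}-3-{[tert-butyl(dimethyl)silyl]oxy}-2,2,5a-trimethyloctahydro-1-benzoxepin-7(2H)-one (epimers at the sulfonyl carbon) | O[C@H]1CC[C@]2(C)[C@H](CC[C@](C)(O)[C@H]2C(C[C@H]2[C@]3(C)CC[C@H](O[Si](C)(C)C(C)(C)C)C(C)(C)O[C@H]3CCC2=O)S(=O)(=O)c2ccccc2)OC1(C)C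
F6 | step 11 | (3S,5aS,6S,7S,9aS)-6-(iodomethyl)-2,2,5a,7-tetramethyldecahydro-1-benzoxepine-3,7-diyl diacetate | CC(=O)O[C@H]1CC[C@]2(C)[C@H](CC[C@](C)(OC(C)=O)[C@H]2CI)OC1(C)C
F7 | step 11 | (3S,5aS,6S,7S,9aS)-6-{2-[(3S,5aS,6S,9aS)-3-{[tert-butyl(dimethyl)silyl]oxy}-2,2,5a-trimethyl-7-oxodecahydro-1-benzoxepin-6-yl]ethyl}-2,2,5a,7-tetramethyldecahydro-1-benzoxepine-3,7-diyl diacetate | CC(=O)O[C@H]1CC[C@]2(C)[C@H](CC[C@](C)(OC(C)=O)[C@H]2CC[C@H]2[C@]3(C)CC[C@H](O[Si](C)(C)C(C)(C)C)C(C)(C)O[C@H]3CCC2=O)OC1(C)C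
F8 | step 11 | (3S,5aS,6S,7S,9aS)-6-{2-[(3S,5aS,6S,7R,9aS)-3-{[tert-butyl(dimethyl)silyl]oxy}-7-hydroxy-2,2,5a,7-tetramethyldecahydro-1-benzoxepin-6-yl]ethyl}-2,2,5a,7-tetramethyldecahydro-1-benzoxepine-3,7-diyl diacetate | CC(=O)O[C@H]1CC[C@]2(C)[C@H](CC[C@](C)(OC(C)=O)[C@H]2CC[C@H]2[C@]3(C)CC[C@H](O[Si](C)(C)C(C)(C)C)C(C)(C)O[C@H]3CC[C@@]2(C)O)OC1(C)C
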